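We start from the amounts: the free monomer arrives by feed over 50 s, with pre-initiator at 10 mol% of it, and percentages count the whole charge.

- larch: free monomer 0.010 M (fed, over 50 s); pre-initiator 10 mol%; the very flask that is asked about, followed so far; the fed solution adds 1.0 times the starting volume
- flask: free monomer 0.010 M (fed, over 50 s); pre-initiator 10 mol%; time 2.5 min; the fed solution adds 1.0 times the starting volume

larch run (percent of the free monomer charged)

| time / s | monomer in chains / % | free monomer / % |
|---|---|---|
| 12.0 | 0.6 | 23.4 |
| 25.0 | 3.8 | 45.7 |
| 30.0 | 10.3 | 50.3 |
| 50.0 | 22.5 | 78.5 |

(readings scatter by 1 percentage point)

- charges are per starting volume, the dose included; the dosed solution carries all of it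
- the average divides the monomer in chains by the number of chains begun, living and dead together
- the earlier runs do not show the number of chains; that part of a forecast is a guess
- percentages count the whole charge, also what has not yet gone in

* average number of monomer units in a chain (chains begun, living or dead) at 2.5 min
* part of the free monomer that has reacted at 2.5 min

From 25.0 s to 50.0 s, monomer entering chains over the mean free monomer gives a pseudo-first-order constant of 0.0120 s⁻¹. This is a reading, and it is up from 0.00712 s⁻¹ between 12.0 s and 25.0 s.

The reading at the end of the feed contributes 0.242, and the remaining 100 s at our constant add 1.20. The sum, 1.45, is the exposure, the natural logarithm of charged over free monomer left.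

Our reckoning therefore leaves 23.5% free monomer and gives c = 76.5%, a low estimate if the constant keeps rising. One number is not enough for dp, since the readings show no chain count: if each pre-initiator began a chain, dp would be 7.65.

The forecast gives c = 77% and dp = 11, reasoning that “active centres are slowly being generated from the pre-initiator”.

The flask gives c = 82.4% and dp = 9.22.

    free monomer + initiator → living end + monomer in chains (k = 133 L mol⁻¹ s⁻¹)
    free monomer + living end → monomer in chains + living end, rate k2*[living end]*[free monomer] (k = 36.8 L mol⁻¹ s⁻¹)
    pre-initiator ⇌ initiator (K = 0.490, k = 0.0179 s⁻¹)

The free monomer left in the flask, 18%, is an exposure of 1.74, more than our 1.45. After the feed, the flask's constant averaged 0.0149 s⁻¹. A neighbouring flask keeps the loadings with 0.0040 M of free monomer, 0.400 of this flask's charge, and its living end at 2.50 min stands at 0.392 of this flask's. Scaling this flask's exposure by the charge gives 0.695 for the neighbouring flask, hence 49.9% free monomer left; the neighbouring flask holds 49%.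

(The numbers in the tables stem from a simulated flask for substances that don't exist; noise was put on by code.)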